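**Plan**
- Feature used: ring C (the resorcinol ring of the dihydrobenzofuran) is held to the eight-membered carbocycle through two adjacent carbons, C3a and C4 (benzofuran numbering). Their benzylic partners are dihydrofuran C3 and indane C2. Cutting both aryl–C bonds excises an aryne and contracts the eight-membered ring to a six-membered ring in which these two carbons are a ketone carbonyl and its ester-activated α-carbon.
- Cuts, in retrosynthetic order: eight O–Me bonds; dihydrofuran C2–O and C2–C3 ([4+1] on an o-quinone methide); indane C1–H and C1–aryl; indane C1–C7a (Friedel–Crafts acylation); the two ring C bonds (aryne insertion into the C1–C2 bond of a 2-carboalkoxy-1-tetralone); tetralone C3–C4 and C1–C2 (Michael–Dieckmann annulation).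
- Forward: diarylmethane benzoate (ring B) + chiral cinnamate → 3,4-trans tetralone β-keto ester → aryne ring expansion (adds ring C, makes the eight-membered ring) → indanone (closure on ring A) → 1-aryl indane → dihydrofuran → global demethylation.
- Stereochemistry: absolute control comes from 8-phenylmenthol on the cinnamate, which sets the two centres that become indane C3 and the diarylmethine. Indane C2 is set by equilibration (trans), indane C1 by hydride delivery anti to ring C, dihydrofuran C3 by ylide attack on the open face of the o-quinone methide, and C2 by trans-selective closure.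

Key step: step 6

Remark: the auxiliary is taken as the enantiomer whose shielding of one enoate face leads to the (3S,4R) tetralone (s-trans enoate, π-stacked phenyl). One calibration run settles the choice; the diastereomers are separable in either case.

**Step 1**
Reactants: 1 methyl 2-bromo-3,5-dimethoxybenzoate; 2 (4-methoxybenzyl)zinc chloride
Product: 3 methyl 3,5-dimethoxy-2-(4-methoxybenzyl)benzoate
Conditions: Pd(OAc)2 (2 mol %), SPhos (4 mol %), THF, 60 °C
Reagents that add atoms: none
Why: Negishi coupling; the benzylzinc transmetalates to the aryl–Pd–Br species formed by oxidative addition of the hindered aryl bromide to zerovalent palladium, and the methyl ester tolerates the organozinc.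

**Step 2**
Reactants: 4 (E)-3,5-dimethoxycinnamic acid; 5 8-phenylmenthol (the enantiomer that delivers the (3S,4R) tetralone in step 3)
Product: 6 8-phenylmenthyl (E)-3-(3,5-dimethoxyphenyl)acrylate
Conditions: DCC, DMAP (cat.), CH2Cl2, 0 °C to rt
Reagents that add atoms: none
Why: Steglich esterification of the hindered secondary alcohol through the acylpyridinium; the E-alkene is untouched.

**Step 3**
Reactants: 3 methyl 3,5-dimethoxy-2-(4-methoxybenzyl)benzoate; 6 8-phenylmenthyl (E)-3-(3,5-dimethoxyphenyl)acrylate
Product: 9 8-phenylmenthyl (2R,3S,4R)-3-(3,5-dimethoxyphenyl)-5,7-dimethoxy-4-(4-methoxyphenyl)-1-oxo-1,2,3,4-tetrahydronaphthalene-2-carboxylate, via benzylic lithio species 7 (not isolated), via lithium ester enolate 8 (not isolated)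
Conditions: LiN(i-Pr)2, THF, −78 °C; then 6, −78 to 0 °C; aq. NH4Cl
Reagents that add atoms: none
Why: Staunton–Weinreb annulation (lateral lithiation, Michael addition, Dieckmann closure with loss of methoxide); the 1,4-addition should occur on the enoate face not covered by the π-stacked phenyl of the auxiliary, which fixes C3, the chelated arrangement with the anisyl group outward should give the 3,4-trans pair, and the enolisable C2 settles trans to the C3 aryl.

**Step 4**
Reactants: 10 3,5-dimethoxyphenol
Product: 11 2-bromo-3,5-dimethoxyphenol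
Conditions: NBS (1.0 equiv), i-Pr2NH (10 mol %), CH2Cl2, −78 °C
Reagents that add atoms: N-bromosuccinimide O=C1CCC(=O)N1Br
Why: Amine-catalysed ortho-selective electrophilic bromination of a phenol, at the position ortho to OH and para to a methoxy group.

**Step 5**
Reactants: 11 2-bromo-3,5-dimethoxyphenol
Product: 14 3,5-dimethoxy-2-(trimethylsilyl)phenyl triflate, via aryl silyl ether 12 (not isolated), via lithium silylphenoxide 13 (not isolated)
Conditions: (Me3Si)2NH, THF, 65 °C; evaporate; n-BuLi, THF, −100 °C; Tf2O, −100 °C to rt
Reagents that add atoms: hexamethyldisilazane C[Si](C)(C)N[Si](C)(C)C; triflic anhydride O=S(=O)(OS(=O)(=O)C(F)(F)F)C(F)(F)F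
Why: O-silylation, bromine–lithium exchange and 1,3 O-to-C silyl shift (retro-Brook) place silicon on carbon, and the resulting phenoxide is triflated; this is the standard one-pot route to o-silylaryl triflates.

**Step 6**
Reactants: 9 tetralone β-keto ester; 14 3,5-dimethoxy-2-(trimethylsilyl)phenyl triflate
Product: 17 ring-expanded dibenzocyclooctenone keto ester (8-phenylmenthyl ester; all-trans bridge), via aryne 15 (not isolated), via benzocyclobutenoxide 16 (not isolated)
Conditions: CsF (2.5 equiv), MeCN, 80 °C
Reagents that add atoms: none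
Why: Fluoride desilylates 14 and triflate leaves to give aryne 15; the cesium enolate of 9 adds through its α-carbon to the aryne carbon remote from the flanking methoxy group, the aryl anion so formed (ortho to that methoxy) adds to the adjacent ring ketone to give benzocyclobutenoxide 16, and strain-driven retro-aldol cleavage of the former C1–C2 bond of the tetralone releases the ester enolate, which is protonated. The closest known reaction is the aryne acyl-alkylation of β-keto esters, including its use on cyclic β-keto esters for two-carbon ring expansion and with 3,5-dioxygenated arynes. The only ring closed directly is the transient four-membered ring (4-exo-trig, aryl anion on ketone); the eight-membered ring arises by fragmentation of the fused bicycle and not by a medium-ring cyclisation, and ring C becomes fused to it. The one stereocentre touched is the ester-bearing carbon (future indane C2), which is re-formed by protonation, stays epimerisable and should settle trans to the neighbouring aryl; the two diarylmethine centres are not involved. The step needs aryne regioselectivity (secured by the methoxy group next to the triple bond, which directs the nucleophile to the distal carbon so that the ketone ends ortho to OMe), C- over O-arylation (soft cesium enolate in MeCN) and attack of the aryl anion on the ketone and not the ester (the ketone is more electrophilic and the ester is shielded by the auxiliary).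

**Step 7**
Reactants: 17 ring-expanded keto ester
Product: 18 o-hydroxy diaryl ketone ester (ring C methoxy next to the ketone cleaved)
Conditions: BCl3 (1.5 equiv), CH2Cl2, −78 to 0 °C; aq. NaHCO3
Reagents that add atoms: none
Why: Chelation-controlled demethylation; BCl3 bound to the diaryl ketone cleaves only the methoxy group ortho to it, leaving the six other aryl methyl ethers and the ester.

**Step 8**
Reactants: 18 o-hydroxy diaryl ketone ester
Product: 19 carboxylic acid
Conditions: KOH, EtOH/H2O, 80 °C; then aq. HCl
Reagents that add atoms: potassium hydroxide [K+].[OH-]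
Why: Saponification (acyl–oxygen cleavage) of the hindered ester releases the acid and returns the auxiliary; the α-aryl centre can equilibrate under base and should stay trans to the neighbouring aryl.

**Step 9**
Reactants: 19 carboxylic acid
Product: 20 indanone (5,7-dimethoxy-1-indanone fused trans to the eight-membered ring)
Conditions: P2O5/MeSO3H, rt to 40 °C
Reagents that add atoms: none
Why: Intramolecular Friedel–Crafts acylation; the acylium ion attacks the ortho position of the 3,5-dimethoxyphenyl group (ring A, ortho/para to both methoxy groups) in a five-membered closure, and the enolisable indane C2 should keep the trans relation to C3.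

**Step 10**
Reactants: 20 indanone; 21 (4-methoxyphenyl)magnesium bromide
Product: 22 tertiary 1-aryl-1-indanol
Conditions: 21 (5 equiv), CeCl3 (5 equiv), THF, −78 to 0 °C; aq. NH4Cl
Reagents that add atoms: none
Why: Organocerium 1,2-addition (Imamoto conditions) to the readily enolisable 2-aryl indanone; the first equivalent turns the phenol into a phenoxide that deactivates the conjugated diaryl ketone, so only the indanone carbonyl should be arylated.

**Step 11**
Reactants: 22 tertiary 1-aryl-1-indanol
Product: 23 1,2-cis-diaryl indane keto phenol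
Conditions: Et3SiH (10 equiv), CF3CO2H, CH2Cl2, −40 °C
Reagents that add atoms: none
Why: Ionic hydrogenation; acid ionises the tertiary, doubly benzylic alcohol and Et3SiH should deliver hydride to the planar cation on the face anti to the ring C aryl at indane C2, giving the 1,2-cis diaryl indane, while low temperature and excess silane favour capture over loss of the C2 proton and spare the hydrogen-bonded ketone.

**Step 12**
Reactants: 23 1,2-cis-diaryl indane keto phenol
Product: 24 o-hydroxybenzhydrol
Conditions: NaBH4, THF/MeOH, 0 °C to rt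
Reagents that add atoms: none
Why: Borohydride reduction of the o-hydroxy diaryl ketone; the new carbinol centre is erased in the next step, so its configuration is irrelevant.

**Step 13**
Reactants: 24 o-hydroxybenzhydrol; 25 4-methoxybenzyl bromide
Product: 27 octamethyl ether of the target, via o-quinone methide 26 (not isolated)
Conditions: tetrahydrothiophene, Cs2CO3, MeCN, rt to 50 °C
Reagents that add atoms: none
Why: Formal [4+1] annulation of an o-quinone methide with a sulfur ylide; base-induced loss of water gives 26, the benzylide made in the flask from 25 and tetrahydrothiophene should add to the methide carbon on the face away from the neighbouring 4-methoxyphenyl-bearing methine and the indane, and the phenoxide displaces the sulfide (5-exo-tet) from the anti betaine to give the trans 2,3-diaryl dihydrofuran.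

**Step 14**
Reactants: 27 octamethyl ether of the target
Product: 28 target
Conditions: BBr3 (excess), CH2Cl2, −78 to 0 °C; then MeOH/H2O
Reagents that add atoms: none
Why: Lewis acid-mediated cleavage of all eight aryl methyl ethers (bromide attack at methyl of the boron-complexed ethers), run cold to avoid ionising the benzylic C2–O bond of the dihydrofuran.

**Compound list**
1 | methyl 2-bromo-3,5-dimethoxybenzoate | COC(=O)c1cc(OC)cc(OC)c1Br | starting material
2 | (4-methoxybenzyl)zinc chloride (THF solution) | COc1ccc(C[Zn]Cl)cc1 | starting material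
3 | methyl 3,5-dimethoxy-2-(4-methoxybenzyl)benzoate | COC(=O)c1cc(OC)cc(OC)c1Cc1ccc(OC)cc1 | intermediate
4 | (E)-3,5-dimethoxycinnamic acid | COc1cc(/C=C/C(=O)O)cc(OC)c1 | starting material
5 | 8-phenylmenthol, 5-methyl-2-(2-phenylpropan-2-yl)cyclohexan-1-ol (one enantiomer; drawn without its configuration here and in 6, 8, 9, 16 to 18 and F1) | CC(C)(c1ccccc1)C1CCC(C)CC1O | starting material
6 | 8-phenylmenthyl (E)-3-(3,5-dimethoxyphenyl)acrylate | CC(C)(c1ccccc1)C1CCC(C)CC1OC(=O)/C=C/c1cc(OC)cc(OC)c1 | intermediate
7 | benzylic lithio derivative of 3 (lithium on the diarylmethane carbon) | COC(=O)c1cc(OC)cc(OC)c1C([Li])c1ccc(OC)cc1 | intermediate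
8 | lithium ester enolate from 1,4-addition of 7 to 6 (new centres as in 9) | CC(C)(c1ccccc1)C1CCC(C)CC1OC(O[Li])=C[C@@H](c1cc(OC)cc(OC)c1)[C@H](c1ccc(OC)cc1)c1c(OC)cc(OC)cc1C(=O)OC | intermediate
9 | 8-phenylmenthyl (2R,3S,4R)-3-(3,5-dimethoxyphenyl)-5,7-dimethoxy-4-(4-methoxyphenyl)-1-oxo-1,2,3,4-tetrahydronaphthalene-2-carboxylate (2,3-trans, 3,4-trans; in equilibrium with its enol) | CC(C)(c1ccccc1)C1CCC(C)CC1OC(=O)[C@@H]1[C@@H](c2cc(OC)cc(OC)c2)[C@H](c2ccc(OC)cc2)c2c(OC)cc(OC)cc2C1=O | intermediate
10 | 3,5-dimethoxyphenol | COc1cc(O)cc(OC)c1 | starting material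
11 | 2-bromo-3,5-dimethoxyphenol | COc1cc(O)c(Br)c(OC)c1 | intermediate
12 | (2-bromo-3,5-dimethoxyphenoxy)trimethylsilane | COc1cc(O[Si](C)(C)C)c(Br)c(OC)c1 | intermediate
13 | lithium 3,5-dimethoxy-2-(trimethylsilyl)phenoxide | COc1cc(O[Li])c([Si](C)(C)C)c(OC)c1 | intermediate
14 | 3,5-dimethoxy-2-(trimethylsilyl)phenyl trifluoromethanesulfonate | COc1cc(OS(=O)(=O)C(F)(F)F)c([Si](C)(C)C)c(OC)c1 | intermediate
15 | 3,5-dimethoxybenzyne (1,2-didehydro-3,5-dimethoxybenzene) | COC1=CC(OC)=CC#C1 | intermediate
16 | cesium benzocyclobutenoxide (aryne carbons bonded to C2 and C1 of tetralone 9; ring-fusion centres unassigned) | CC(C)(c1ccccc1)C1CCC(C)CC1OC(=O)C12[C@@H](c3cc(OC)cc(OC)c3)[C@H](c3ccc(OC)cc3)c3c(OC)cc(OC)cc3C1([O-])c1c(OC)cc(OC)cc12.[Cs+] | intermediate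
17 | ring-expanded keto ester: dibenzo[a,d]cyclooctenone with the ketone between rings B and C; three-carbon bridge CH(CO2-8-phenylmenthyl) next to ring C, then CH(3,5-dimethoxyphenyl), then CH(4-methoxyphenyl) next to ring B, all trans; two OMe on each of rings B and C | CC(C)(c1ccccc1)C1CCC(C)CC1OC(=O)[C@@H]1[C@@H](c2cc(OC)cc(OC)c2)[C@H](c2ccc(OC)cc2)c2c(OC)cc(OC)cc2C(=O)c2c(OC)cc(OC)cc21 | intermediate
18 | as 17 with the ring C methoxy ortho to the ketone converted to OH | CC(C)(c1ccccc1)C1CCC(C)CC1OC(=O)[C@@H]1[C@@H](c2cc(OC)cc(OC)c2)[C@H](c2ccc(OC)cc2)c2c(OC)cc(OC)cc2C(=O)c2c(O)cc(OC)cc21 | intermediate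
19 | carboxylic acid corresponding to 18 | OC(=O)[C@@H]1[C@@H](c2cc(OC)cc(OC)c2)[C@H](c2ccc(OC)cc2)c2c(OC)cc(OC)cc2C(=O)c2c(O)cc(OC)cc21 | intermediate
20 | indanone: ring A acylated by the acid carbon; 5,7-dimethoxyindan-1-one trans-fused (C2/C3) to the eight-membered ring | O=C2c3c(OC)cc(OC)cc3[C@H]3[C@H](c4ccc(OC)cc4)c4c(OC)cc(OC)cc4C(=O)c4c(O)cc(OC)cc4[C@H]23 | intermediate
21 | (4-methoxyphenyl)magnesium bromide (THF solution) | COc1ccc([Mg]Br)cc1 | starting material
22 | tertiary alcohol from addition of 21 to the indanone carbonyl of 20 (carbinol centre unassigned) | COc1ccc(C2(O)c3c(OC)cc(OC)cc3[C@H]3[C@H](c4ccc(OC)cc4)c4c(OC)cc(OC)cc4C(=O)c4c(O)cc(OC)cc4[C@H]23)cc1 | intermediate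
23 | 1-(4-methoxyphenyl)indane with H1/H2 cis and H2/H3 trans, still bearing the o-hydroxy diaryl ketone | COc1ccc([C@@H]2c3c(OC)cc(OC)cc3[C@H]3[C@H](c4ccc(OC)cc4)c4c(OC)cc(OC)cc4C(=O)c4c(O)cc(OC)cc4[C@H]23)cc1 | intermediate
24 | o-hydroxybenzhydrol from reduction of the ketone of 23 (carbinol centre unassigned) | COc1ccc([C@@H]2c3c(OC)cc(OC)cc3[C@H]3[C@H](c4ccc(OC)cc4)c4c(OC)cc(OC)cc4C(O)c4c(O)cc(OC)cc4[C@H]23)cc1 | intermediate
25 | 4-methoxybenzyl bromide | COc1ccc(CBr)cc1 | starting material
26 | o-quinone methide of ring C (exocyclic C=C to the future dihydrofuran C3) | COc1ccc([C@@H]2c3c(OC)cc(OC)cc3[C@H]3[C@H](c4ccc(OC)cc4)c4c(OC)cc(OC)cc4C=C4C(=O)C=C(OC)C=C4[C@H]23)cc1 | intermediate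
27 | octamethyl ether of the target | COc1ccc([C@@H]2c3c(OC)cc(OC)cc3[C@H]3[C@H](c4ccc(OC)cc4)c4c(OC)cc(OC)cc4[C@@H]4c5c(cc(OC)cc5[C@H]23)O[C@H]4c2ccc(OC)cc2)cc1 | intermediate
28 | target | Oc1ccc([C@@H]2c3c(O)cc(O)cc3[C@H]3[C@H](c4ccc(O)cc4)c4c(O)cc(O)cc4[C@@H]4c5c(cc(O)cc5[C@H]23)O[C@H]4c2ccc(O)cc2)cc1 | target

**Step count and risks**
Total: 14 steps. Longest linear sequence: 11 steps (steps 1, 3 and 6 to 14; the branch through steps 4 and 5 is equally long).

Steps most likely to fail:

Step 6. The hindered, β-aryl-flanked enolate may be arylated on oxygen, the aryl anion may be protonated before it reaches the ketone (plain α-arylation without ring expansion), or the product may be arylated a second time. The fallback sets out from 9 and comes back at 17. The potassium enolate of 9 (t-BuOK, toluene) would be arylated with (2-bromo-3,5-dimethoxyphenyl)(mesityl)iodonium triflate to give the quaternary α-(2-bromoaryl) keto ester F1. Bromine–lithium exchange (n-BuLi, THF, −100 °C) then lets the aryllithium add to the neighbouring ring ketone (Parham-type cyclisation), and the benzocyclobutenoxide 16 fragments as in the one-pot process to give 17.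

Step 13. The phenoxide may be O-benzylated by the bromide or the sulfonium salt, dehydration to the o-quinone methide may be slow, or the ylide may rearrange before it is trapped. The fallback sets out from 24 and comes back at 27. Treating 24 with p-toluenesulfinic acid (CH2Cl2, rt) would give the bench-stable sulfone F2. With 2.2 equiv of lithiated 4-methoxybenzyl phenyl sulfide (THF, −78 °C), the first equivalent releases the o-quinone methide 26 and the second adds to it from the open face to give the α-phenylthio phenol F3. S-Methylation (MeOTf, 2,6-di-tert-butyl-4-methylpyridine, CH2Cl2, 0 °C) makes the sulfide a leaving group, and the phenol closes the trans dihydrofuran of 27.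

Step 3. Facial discrimination by the auxiliary in the conjugate addition may be poor, and 1,2-addition or self-condensation of the benzylic anion may compete. The fallback sets out from 3 and comes back at the stage of 9. The same annulation with commercial methyl (E)-3,5-dimethoxycinnamate (LiN(i-Pr)2, THF, −78 to 0 °C) would give the racemic trans,trans methyl keto ester F4. Thermal transesterification with (−)-8-phenylmenthol F6 (DMAP, toluene, 110 °C, loss of methanol through the acylketene) converts it into F7 and its diastereomer F5, which are separated by crystallisation or chromatography; F7 is carried on in place of 9.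

**Further compounds**
F1 | step 6 | 8-phenylmenthyl 2-(2-bromo-3,5-dimethoxyphenyl) derivative of keto ester 9 (quaternary C2, configuration unassigned) | CC(C)(c1ccccc1)C1CCC(C)CC1OC(=O)C1(c2cc(OC)cc(OC)c2Br)[C@@H](c2cc(OC)cc(OC)c2)[C@H](c2ccc(OC)cc2)c2c(OC)cc(OC)cc2C1=O
F2 | step 13 | p-tolyl sulfone replacing the carbinol OH of 24 (sulfone-bearing centre unassigned) | COc1ccc([C@@H]2c3c(OC)cc(OC)cc3[C@H]3[C@H](c4ccc(OC)cc4)c4c(OC)cc(OC)cc4C(S(=O)(=O)c4ccc(C)cc4)c4c(O)cc(OC)cc4[C@H]23)cc1
F3 | step 13 | phenol bearing CH(SPh)(4-methoxyphenyl) on the future dihydrofuran C3 (thioether centre unassigned) | COc1ccc([C@@H]2c3c(OC)cc(OC)cc3[C@H]3[C@H](c4ccc(OC)cc4)c4c(OC)cc(OC)cc4[C@@H](C(Sc4ccccc4)c4ccc(OC)cc4)c4c(O)cc(OC)cc4[C@H]23)cc1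
F4 | step 3 | racemic methyl trans,trans-3-(3,5-dimethoxyphenyl)-5,7-dimethoxy-4-(4-methoxyphenyl)-1-oxo-1,2,3,4-tetrahydronaphthalene-2-carboxylate (one enantiomer drawn) | COC(=O)[C@@H]1[C@@H](c2cc(OC)cc(OC)c2)[C@H](c2ccc(OC)cc2)c2c(OC)cc(OC)cc2C1=O
F5 | step 3 | (−)-8-phenylmenthyl (2S,3R,4S) diastereomer of F7 | CC(C)(c1ccccc1)[C@@H]1CC[C@@H](C)C[C@H]1OC(=O)[C@H]1[C@H](c2cc(OC)cc(OC)c2)[C@@H](c2ccc(OC)cc2)c2c(OC)cc(OC)cc2C1=O
F6 | step 3 | (−)-8-phenylmenthol, (1R,2S,5R)-5-methyl-2-(2-phenylpropan-2-yl)cyclohexan-1-ol (resolving agent for F4) | CC(C)(c1ccccc1)[C@@H]1CC[C@@H](C)C[C@H]1O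
F7 | step 3 | (−)-8-phenylmenthyl (2R,3S,4R) keto ester from transesterification of F4 with F6 | CC(C)(c1ccccc1)[C@@H]1CC[C@@H](C)C[C@H]1OC(=O)[C@@H]1[C@@H](c2cc(OC)cc(OC)c2)[C@H](c2ccc(OC)cc2)c2c(OC)cc(OC)cc2C1=O
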